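**Retrosynthetic overview**

1. Numbering follows 1H-isochromene (C1, O2, C3, C4, C4a, C5–C8, C8a; ring A = pyran, ring B = carbocycle; side chain C1'–C7'). Ring A is closed last, through the O2–C3 bond, by 6-endo hydroalkoxylation of the C1 hydroxyl onto a C3≡C4 alkyne carried by a ring B enynone (25 to 26).
2. Ring B is closed first, in one flask, by a [3+3] annulation. C7–C8 comes from a reductive aldol of 2,3-butanedione (as its divalent-tin enediolate) with the C8 aldehyde; C4a=C5 comes from an intramolecular Mukaiyama aldol–elimination of the resulting C5 methyl ketone onto the C4a ketal.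
3. Enabling feature: in ring B the C6 carbonyl sits between vinylic C5 and the quaternary carbinol C7(CH3)(OH), so C5–C6–C7 is an acetoin unit (biacetyl one oxidation level down) that can serve as a 1,3-bis-nucleophile. C8 (carbinol) and C4a (enone beta-carbon) are 1,3-related electrophilic positions across C8a, and the fully substituted C7 blocks dehydration and aromatisation of the aldol.
4. The aldehyde–ketal partner 18 comes from an Evans titanium-enolate alkylation with triethyl orthopropiolate (sets C8a, brings the masked C4a ketone and the C3≡C4 alkyne) and a Sonogashira coupling with vinyl iodide 8.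
5. Vinyl iodide 8 comes from L-isoleucic acid (C4' and C5' from the chiral pool, C3' by chelation-controlled methyl Grignard addition to an alpha-hydroxy ynone).

Key step: step 11

Assumption: 3-[(tert-butyldimethylsilyl)oxy]propanoic acid (10) is taken as a catalogue compound; otherwise it follows from methyl 3-hydroxypropanoate by silylation and saponification.

**Route**

Step 1
Reactants: 1 (2S,3S)-2-hydroxy-3-methylpentanoic acid (L-isoleucic acid)
Product: 2 (2S,3S)-2-hydroxy-N-methoxy-N,3-dimethylpentanamide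
Conditions: MeNH(OMe)·HCl, EDC·HCl, HOBt, N-methylmorpholine, CH2Cl2, 0 °C to rt
Reagents that add atoms: N,O-dimethylhydroxylamine hydrochloride, CNOC.Cl
Why: Carbodiimide amide coupling (EDC/HOBt) of the free alpha-hydroxy acid should give the Weinreb amide without touching C2 or C3, because no strongly activated, base-exposed acyl species persists.

Step 2
Reactants: 2 (2S,3S)-2-hydroxy-N-methoxy-N,3-dimethylpentanamide; 3 ethynylmagnesium bromide
Product: 4 (4S,5S)-4-hydroxy-5-methylhept-1-yn-3-one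
Conditions: HC≡CMgBr (3 equiv), THF, 0 °C; NH4Cl (aq) at −20 °C; used without delay
Reagents that add atoms: none
Why: Weinreb ketone synthesis: after the hydroxyl is deprotonated the alkynyl Grignard reagent adds once, and the magnesium-chelated tetrahedral intermediate survives until work-up, so the ynone should form without over-addition or loss of the alpha stereocenter.

Step 3
Reactants: 4 (4S,5S)-4-hydroxy-5-methylhept-1-yn-3-one
Product: 5 (3R,4S,5S)-3,5-dimethylhept-1-yne-3,4-diol
Conditions: MeMgBr (3.5 equiv), THF, −78 to 0 °C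
Reagents that add atoms: methylmagnesium bromide, C[Mg]Br
Why: Cram-chelate-controlled Grignard addition: the magnesium alkoxide at C4 chelates the ketone oxygen in a five-membered ring and methyl attacks the carbonyl face opposite the sec-butyl group, which should set the tertiary carbinol as 3R.

Step 4
Reactants: 5 (3R,4S,5S)-3,5-dimethylhept-1-yne-3,4-diol
Product: 6 (3R,4S,5S)-3,5-dimethyl-3,4-bis(triethylsilyloxy)hept-1-yne
Conditions: TESOTf, 2,6-lutidine, CH2Cl2, −78 to 0 °C
Reagents that add atoms: triethylsilyl triflate, CC[Si](CC)(CC)OS(=O)(=O)C(F)(F)F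
Why: Silyl triflate/lutidine silylation is strong enough for the tertiary and the hindered secondary hydroxyl and creates no stereocenter.

Step 5
Reactants: 6 (3R,4S,5S)-3,5-dimethyl-3,4-bis(triethylsilyloxy)hept-1-yne
Product: 8 (1E,3R,4S,5S)-1-iodo-3,5-dimethyl-3,4-bis(triethylsilyloxy)hept-1-ene, via alkenylzirconocene chloride 7 (not isolated)
Conditions: Cp2Zr(H)Cl, THF, rt; then I2, 0 °C
Reagents that add atoms: iodine, II
Why: Schwartz hydrozirconation adds Zr–H syn across the terminal alkyne with zirconium on the terminal carbon, and iodinolysis of the C–Zr bond with retention should give the E-vinyl iodide only.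

Step 6
Reactants: 9 (S)-4-benzyl-1,3-oxazolidin-2-one; 10 3-[(tert-butyldimethylsilyl)oxy]propanoic acid
Product: 12 (4S)-4-benzyl-3-{3-[(tert-butyldimethylsilyl)oxy]propanoyl}-1,3-oxazolidin-2-one, via mixed pivalic anhydride 11 (not isolated)
Conditions: PivCl, Et3N, THF, −20 °C; then 9, LiCl, −20 °C to rt
Reagents that add atoms: none
Why: N-acylation of the oxazolidinone through the mixed pivalic anhydride (Evans auxiliary acylation, LiCl/Et3N variant) is routine and involves no stereocenter other than that of the auxiliary.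

Step 7
Reactants: 12 (4S)-4-benzyl-3-{3-[(tert-butyldimethylsilyl)oxy]propanoyl}-1,3-oxazolidin-2-one; 13 3,3,3-triethoxyprop-1-yne (triethyl orthopropiolate)
Product: 15 (4S)-4-benzyl-3-[(2R)-2-{[(tert-butyldimethylsilyl)oxy]methyl}-3,3-diethoxypent-4-ynoyl]-1,3-oxazolidin-2-one, via titanium enolate 14 (not isolated)
Conditions: TiCl4, iPr2NEt, CH2Cl2, 0 °C; then 13, 0 °C
Reagents that add atoms: none
Why: Evans titanium-enolate alkylation with an orthoester: the orthoester ionises to a diethoxycarbenium ion that is captured by the chelated Z-enolate on the face opposite the benzyl group, which should set the future C8a (R in 15) and deliver the C4a ketone already masked as its diethyl ketal.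

Step 8
Reactants: 15 (4S)-4-benzyl-3-[(2R)-2-{[(tert-butyldimethylsilyl)oxy]methyl}-3,3-diethoxypent-4-ynoyl]-1,3-oxazolidin-2-one
Product: 16 (2R)-2-{[(tert-butyldimethylsilyl)oxy]methyl}-3,3-diethoxypent-4-yn-1-ol
Conditions: LiBH4, MeOH (1 equiv), THF, 0 °C
Reagents that add atoms: none
Why: Reductive cleavage of the acyl oxazolidinone with LiBH4 attacks the exocyclic carbonyl, releases the auxiliary and leaves the ketal, alkyne, silyl ether and alpha stereocenter untouched.

Step 9
Reactants: 16 (2R)-2-{[(tert-butyldimethylsilyl)oxy]methyl}-3,3-diethoxypent-4-yn-1-ol; 8 (1E,3R,4S,5S)-1-iodo-3,5-dimethyl-3,4-bis(triethylsilyloxy)hept-1-ene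
Product: 17 (2R,6E,8R,9S,10S)-2-{[(tert-butyldimethylsilyl)oxy]methyl}-3,3-diethoxy-8,10-dimethyl-8,9-bis(triethylsilyloxy)dodec-6-en-4-yn-1-ol
Conditions: PdCl2(PPh3)2 (5 mol %), CuI (10 mol %), Et3N, THF, rt
Reagents that add atoms: none
Why: Sonogashira coupling of a terminal alkyne with a vinyl iodide proceeds with retention of the E geometry under mild amine conditions that the ketal and silyl ethers tolerate.

Step 10
Reactants: 17 (2R,6E,8R,9S,10S)-2-{[(tert-butyldimethylsilyl)oxy]methyl}-3,3-diethoxy-8,10-dimethyl-8,9-bis(triethylsilyloxy)dodec-6-en-4-yn-1-ol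
Product: 18 (2S,6E,8R,9S,10S)-2-{[(tert-butyldimethylsilyl)oxy]methyl}-3,3-diethoxy-8,10-dimethyl-8,9-bis(triethylsilyloxy)dodec-6-en-4-ynal
Conditions: Dess–Martin periodinane, NaHCO3, CH2Cl2, 0 °C to rt; used crude
Reagents that add atoms: none
Why: Dess–Martin oxidation under bicarbonate buffer is neutral enough to give the alpha-branched aldehyde without epimerising C8a or eliminating the beta-silyloxy or beta-ethoxy groups.

Step 11
Reactants: 18 (2S,6E,8R,9S,10S)-2-{[(tert-butyldimethylsilyl)oxy]methyl}-3,3-diethoxy-8,10-dimethyl-8,9-bis(triethylsilyloxy)dodec-6-en-4-ynal; 19 butane-2,3-dione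
Product: 24 (4S,5S,6R)-4-{[(tert-butyldimethylsilyl)oxy]methyl}-3-[(3E,5R,6S,7S)-5,7-dimethyl-5,6-bis(triethylsilyloxy)non-3-en-1-yn-1-yl]-6-methyl-5,6-bis(trimethylsilyloxy)cyclohex-2-en-1-one, via tin enediolate 20 (not isolated), via stannylene aldolate 21 (not isolated), via tris-silyl enol ether 22 (not isolated), via ethoxy ketone 23 (not isolated)
Conditions: 19, activated Sn powder, THF, 0 °C; then 18, −20 to 0 °C; solvent switch to CH2Cl2; TMSOTf (3.3 equiv), iPr2NEt (1.1 equiv), −78 to −20 °C; then DBU, 0 °C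
Reagents that add atoms: trimethylsilyl triflate, C[Si](C)(C)OS(=O)(=O)C(F)(F)F
Why: Proposed new method: zerovalent tin reduces 2,3-butanedione to the cyclic divalent-tin enediolate 20, a symmetric equivalent of an acetoin C7/C5 bis-nucleophile, whose aldol addition to aldehyde 18 forms C7–C8 (closest known type: Mukaiyama's reductive aldol of 1,2-diketones through divalent-tin enediolates); after O-silylation the methyl ketone is enol-silylated at C5, the only enolisable position once C7 is quaternary, and 22 adds to the oxocarbenium ion that TMSOTf releases from the C4a diethyl ketal (closest known type: intramolecular Mukaiyama aldol addition to a ketal), after which DBU removes ethanol from beta-ethoxy ketone 23 to give the C4a=C5 enone. Ring B closes in a 6-(enolendo)-exo-trig mode on the planar oxocarbenium carbon. C8 is set by Felkin–Anh attack on 18 anti to the bulky quaternary ketal carbon on C8a (the C1 silyl ether does not chelate), which puts O8 trans to C1 in the ring. C7 is set in the tin-bridged, norbornane-like transition state (the counterpart of a Zimmerman–Traxler chair of a Z-enolate) with the aldehyde substituent exo, which puts O7 syn to O8 in the open chain and hence trans in ring B, with the methyl group cis to O8. The step needs the aldehyde to react before the ketal, which the neutral tin enediolate (unable to ionise a ketal) and the slow-ionising acetylenic ketal should secure; it needs one regiochemistry, which the symmetric C4 donor and the quaternary C7 secure, the latter also blocking dehydration and aromatisation of the aldol.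

Step 12
Reactants: 24 (4S,5S,6R)-4-{[(tert-butyldimethylsilyl)oxy]methyl}-3-[(3E,5R,6S,7S)-5,7-dimethyl-5,6-bis(triethylsilyloxy)non-3-en-1-yn-1-yl]-6-methyl-5,6-bis(trimethylsilyloxy)cyclohex-2-en-1-one
Product: 25 (4S,5S,6R)-3-[(3E,5R,6S,7S)-5,6-dihydroxy-5,7-dimethylnon-3-en-1-yn-1-yl]-5,6-dihydroxy-4-(hydroxymethyl)-6-methylcyclohex-2-en-1-one
Conditions: HF·pyridine, pyridine, THF, 0 °C to rt
Reagents that add atoms: none
Why: Fluoride-driven Si–O cleavage (global desilylation with buffered HF·pyridine) removes all five silyl groups under weakly acidic conditions that should avoid retro-aldol opening of ring B and elimination at C8.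

Step 13
Reactants: 25 (4S,5S,6R)-3-[(3E,5R,6S,7S)-5,6-dihydroxy-5,7-dimethylnon-3-en-1-yn-1-yl]-5,6-dihydroxy-4-(hydroxymethyl)-6-methylcyclohex-2-en-1-one
Product: 26 (7R,8S,8aS)-3-[(1E,3R,4S,5S)-3,4-dihydroxy-3,5-dimethylhept-1-en-1-yl]-7,8-dihydroxy-7-methyl-1,7,8,8a-tetrahydro-6H-isochromen-6-one
Conditions: AuCl(PPh3) (5 mol %), AgOTf (5 mol %), THF, rt
Reagents that add atoms: none
Why: Monovalent-gold-catalysed 6-endo-dig hydroalkoxylation (cycloisomerisation) closes ring A because the primary C1 hydroxyl adds to C3, the electrophilic delta position of the ynenone that is also cation-stabilised by the side-chain alkene, whereas the other hydroxyls could reach the alkyne only through bridged or trans-alkene-spanning rings; no stereocenter is formed.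

**Compound list**

1 | (2S,3S)-2-hydroxy-3-methylpentanoic acid | CC[C@H](C)[C@H](O)C(=O)O | starting material
2 | (2S,3S)-2-hydroxy-N-methoxy-N,3-dimethylpentanamide | CC[C@H](C)[C@H](O)C(=O)N(C)OC | intermediate
3 | ethynylmagnesium bromide | C#C[Mg]Br | starting material
4 | (4S,5S)-4-hydroxy-5-methylhept-1-yn-3-one | CC[C@H](C)[C@H](O)C(=O)C#C | intermediate
5 | (3R,4S,5S)-3,5-dimethylhept-1-yne-3,4-diol | CC[C@H](C)[C@H](O)[C@](C)(O)C#C | intermediate
6 | (3R,4S,5S)-3,5-dimethyl-3,4-bis(triethylsilyloxy)hept-1-yne | CC[C@H](C)[C@H](O[Si](CC)(CC)CC)[C@](C)(O[Si](CC)(CC)CC)C#C | intermediate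
7 | chlorobis(cyclopentadienyl)[(1E,3R,4S,5S)-3,5-dimethyl-3,4-bis(triethylsilyloxy)hept-1-en-1-yl]zirconium | CC[C@H](C)[C@H](O[Si](CC)(CC)CC)[C@](C)(O[Si](CC)(CC)CC)/C=C/[Zr](Cl)(C1C=CC=C1)C1C=CC=C1 | intermediate
8 | (1E,3R,4S,5S)-1-iodo-3,5-dimethyl-3,4-bis(triethylsilyloxy)hept-1-ene | CC[C@H](C)[C@H](O[Si](CC)(CC)CC)[C@](C)(O[Si](CC)(CC)CC)/C=C/I | intermediate
9 | (S)-4-benzyl-1,3-oxazolidin-2-one | O=C1OC[C@H](Cc2ccccc2)N1 | starting material
10 | 3-[(tert-butyldimethylsilyl)oxy]propanoic acid | OC(=O)CCO[Si](C)(C)C(C)(C)C | starting material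
11 | 3-[(tert-butyldimethylsilyl)oxy]propanoic pivalic anhydride | CC(C)(C)C(=O)OC(=O)CCO[Si](C)(C)C(C)(C)C | intermediate
12 | (4S)-4-benzyl-3-{3-[(tert-butyldimethylsilyl)oxy]propanoyl}-1,3-oxazolidin-2-one | O=C1OC[C@H](Cc2ccccc2)N1C(=O)CCO[Si](C)(C)C(C)(C)C | intermediate
13 | 3,3,3-triethoxyprop-1-yne | C#CC(OCC)(OCC)OCC | starting material
14 | trichlorotitanium (Z)-enolate of 12 | O=C1OC[C@H](Cc2ccccc2)N1/C(O[Ti](Cl)(Cl)Cl)=C/CO[Si](C)(C)C(C)(C)C | intermediate
15 | (4S)-4-benzyl-3-[(2R)-2-{[(tert-butyldimethylsilyl)oxy]methyl}-3,3-diethoxypent-4-ynoyl]-1,3-oxazolidin-2-one | O=C1OC[C@H](Cc2ccccc2)N1C(=O)[C@@H](C(OCC)(OCC)C#C)CO[Si](C)(C)C(C)(C)C | intermediate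
16 | (2R)-2-{[(tert-butyldimethylsilyl)oxy]methyl}-3,3-diethoxypent-4-yn-1-ol | C#CC(OCC)(OCC)[C@H](CO)CO[Si](C)(C)C(C)(C)C | intermediate
17 | (2R,6E,8R,9S,10S)-2-{[(tert-butyldimethylsilyl)oxy]methyl}-3,3-diethoxy-8,10-dimethyl-8,9-bis(triethylsilyloxy)dodec-6-en-4-yn-1-ol | CC[C@H](C)[C@H](O[Si](CC)(CC)CC)[C@](C)(O[Si](CC)(CC)CC)/C=C/C#CC(OCC)(OCC)[C@H](CO)CO[Si](C)(C)C(C)(C)C | intermediate
18 | (2S,6E,8R,9S,10S)-2-{[(tert-butyldimethylsilyl)oxy]methyl}-3,3-diethoxy-8,10-dimethyl-8,9-bis(triethylsilyloxy)dodec-6-en-4-ynal | CC[C@H](C)[C@H](O[Si](CC)(CC)CC)[C@](C)(O[Si](CC)(CC)CC)/C=C/C#CC(OCC)(OCC)[C@H](C=O)CO[Si](C)(C)C(C)(C)C | intermediate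
19 | butane-2,3-dione | CC(=O)C(C)=O | starting material
20 | 4,5-dimethyl-1,3,2-dioxastannole (divalent-tin enediolate of 19) | CC1=C(C)O[Sn]O1 | intermediate
21 | aldol adduct of 18 and 19 as its cyclic divalent-tin 7,8-diolate (methyl ketone at C6; 7R,8S,8aS in target numbering) | CC[C@H](C)[C@H](O[Si](CC)(CC)CC)[C@](C)(O[Si](CC)(CC)CC)/C=C/C#CC(OCC)(OCC)[C@@H](CO[Si](C)(C)C(C)(C)C)[C@@H]1O[Sn]O[C@@]1(C)C(C)=O | intermediate
22 | 7,8-bis(trimethylsilyl) ether and C5=C6 trimethylsilyl enol ether of the aldol adduct (ketal intact) | CC[C@H](C)[C@H](O[Si](CC)(CC)CC)[C@](C)(O[Si](CC)(CC)CC)/C=C/C#CC(OCC)(OCC)[C@@H](CO[Si](C)(C)C(C)(C)C)[C@H](O[Si](C)(C)C)[C@@](C)(O[Si](C)(C)C)C(=C)O[Si](C)(C)C | intermediate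
23 | ring B beta-ethoxy ketone (C4a bears ethoxy and the enynyl group, either configuration at C4a; C5 methylene) | CC[C@H](C)[C@H](O[Si](CC)(CC)CC)[C@](C)(O[Si](CC)(CC)CC)/C=C/C#CC1(OCC)CC(=O)[C@](C)(O[Si](C)(C)C)[C@@H](O[Si](C)(C)C)[C@@H]1CO[Si](C)(C)C(C)(C)C | intermediate
24 | (4S,5S,6R)-4-{[(tert-butyldimethylsilyl)oxy]methyl}-3-[(3E,5R,6S,7S)-5,7-dimethyl-5,6-bis(triethylsilyloxy)non-3-en-1-yn-1-yl]-6-methyl-5,6-bis(trimethylsilyloxy)cyclohex-2-en-1-one | CC[C@H](C)[C@H](O[Si](CC)(CC)CC)[C@](C)(O[Si](CC)(CC)CC)/C=C/C#CC1=CC(=O)[C@](C)(O[Si](C)(C)C)[C@@H](O[Si](C)(C)C)[C@@H]1CO[Si](C)(C)C(C)(C)C | intermediate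
25 | (4S,5S,6R)-3-[(3E,5R,6S,7S)-5,6-dihydroxy-5,7-dimethylnon-3-en-1-yn-1-yl]-5,6-dihydroxy-4-(hydroxymethyl)-6-methylcyclohex-2-en-1-one | CC[C@H](C)[C@H](O)[C@](C)(O)/C=C/C#CC1=CC(=O)[C@](C)(O)[C@@H](O)[C@@H]1CO | intermediate
26 | (7R,8S,8aS)-3-[(1E,3R,4S,5S)-3,4-dihydroxy-3,5-dimethylhept-1-en-1-yl]-7,8-dihydroxy-7-methyl-1,7,8,8a-tetrahydro-6H-isochromen-6-one | CC[C@H](C)[C@H](O)[C@](C)(O)/C=C/C1=CC2=CC(=O)[C@](C)(O)[C@@H](O)[C@@H]2CO1 | target

**Step count and risks**

Total step count: 13. Longest linear sequence: 10 steps (steps 1–5 and 9–13).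

Steps most likely to fail:

Step 11 (Proposed new method). What may go wrong:
- premature ionisation of the C4a ketal, so that the carbon nucleophiles add in the wrong order;
- erosion of Felkin–Anh facial selectivity at C8 if the tin centre chelates a ketal oxygen;
- loss of the C8a configuration through enol-ether formation from the oxocarbenium ion;
- incomplete elimination of ethanol.

Fallback with known reactions, from 18 and 19: the divalent-tin enediolate aldol is run alone and worked up with water to give the dihydroxy methyl ketone F1. Silylation (TMSCl, imidazole, DMF) gives the bis(trimethylsilyl) ether F2. Iodine-catalysed ketal cleavage in wet acetone unmasks the ynone F3. Ring B is then closed by a conventional amine-mediated intramolecular aldol condensation (piperidinium acetate, toluene, 40 °C), which comes back to the route at 24.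

Step 7. What may go wrong:
- beta-elimination of the silyloxy group from the titanium enolate;
- attack of the enolate at the alkyne terminus of the propargylic dialkoxycarbenium ion;
- sluggish ionisation of the bulky orthoester.

Fallback, from 12: C-acylation of the lithium enolate (LDA, THF, −78 °C) with 3-(trimethylsilyl)propynoyl chloride, made from the commercial acid, gives the beta-keto imide F4 with the same facial sense. Ketalisation (HC(OEt)3, EtOH, TsOH) gives the diethyl ketal F5. LiBH4 reduction gives the C-silylated alkynyl alcohol F6. K2CO3 in MeOH removes the alkyne silyl group and comes back to the route at 16.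

Step 13. What may go wrong:
- competing 5-exo-dig attack at C4, leading to an alkylidene tetrahydrofuran;
- gold-promoted ionisation of the tertiary allylic alcohol at C3'.

Fallback, from 25: 6-endo iodoetherification (I2, NaHCO3, MeCN, 0 °C), whose regiochemistry is fixed by the more stabilised iodonium opening at C3, gives the 4-iodo pyran F7. Reductive deiodination (Pd(PPh3)4, Bu3SnH, THF, rt) comes back to the route at 26.

Further compounds
F1 | step 11 | aldol adduct of 18 and 19 with free 7,8-diol and C6 methyl ketone (7R,8S,8aS in target numbering) | CC[C@H](C)[C@H](O[Si](CC)(CC)CC)[C@](C)(O[Si](CC)(CC)CC)/C=C/C#CC(OCC)(OCC)[C@@H](CO[Si](C)(C)C(C)(C)C)[C@H](O)[C@@](C)(O)C(C)=O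
F2 | step 11 | 7,8-bis(trimethylsilyl) ether of F1 | CC[C@H](C)[C@H](O[Si](CC)(CC)CC)[C@](C)(O[Si](CC)(CC)CC)/C=C/C#CC(OCC)(OCC)[C@@H](CO[Si](C)(C)C(C)(C)C)[C@H](O[Si](C)(C)C)[C@@](C)(O[Si](C)(C)C)C(C)=O
F3 | step 11 | ynone from F2 (C4a ketone unmasked) | CC[C@H](C)[C@H](O[Si](CC)(CC)CC)[C@](C)(O[Si](CC)(CC)CC)/C=C/C#CC(=O)[C@@H](CO[Si](C)(C)C(C)(C)C)[C@H](O[Si](C)(C)C)[C@@](C)(O[Si](C)(C)C)C(C)=O
F4 | step 7 | (4S)-4-benzyl-3-[(2R)-2-{[(tert-butyldimethylsilyl)oxy]methyl}-3-oxo-5-(trimethylsilyl)pent-4-ynoyl]-1,3-oxazolidin-2-one | O=C1OC[C@H](Cc2ccccc2)N1C(=O)[C@@H](C(=O)C#C[Si](C)(C)C)CO[Si](C)(C)C(C)(C)C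
F5 | step 7 | (4S)-4-benzyl-3-[(2R)-2-{[(tert-butyldimethylsilyl)oxy]methyl}-3,3-diethoxy-5-(trimethylsilyl)pent-4-ynoyl]-1,3-oxazolidin-2-one | O=C1OC[C@H](Cc2ccccc2)N1C(=O)[C@@H](C(OCC)(OCC)C#C[Si](C)(C)C)CO[Si](C)(C)C(C)(C)C
F6 | step 7 | (2R)-2-{[(tert-butyldimethylsilyl)oxy]methyl}-3,3-diethoxy-5-(trimethylsilyl)pent-4-yn-1-ol | C[Si](C)(C)C#CC(OCC)(OCC)[C@H](CO)CO[Si](C)(C)C(C)(C)C
F7 | step 13 | (7R,8S,8aS)-3-[(1E,3R,4S,5S)-3,4-dihydroxy-3,5-dimethylhept-1-en-1-yl]-7,8-dihydroxy-4-iodo-7-methyl-1,7,8,8a-tetrahydro-6H-isochromen-6-one | CC[C@H](C)[C@H](O)[C@](C)(O)/C=C/C1=C(I)C2=CC(=O)[C@](C)(O)[C@@H](O)[C@@H]2CO1
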